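The runs are simulated on assumed constants, and the scatter is random.

| flask | Z | L | remark | time |
|---|---|---|---|---|
| red | 0.25 M | 0.50 M | run made earlier |  |
| blue | 0.25 M | 0.25 M | run made earlier |  |
| teal | 0.25 M | 1 M | run made earlier |  |
| ochre | 0.50 M | 0.50 M | run made earlier |  |
| zeta | 0.25 M (in portions, 5, over 1.0 h) | 0.500 M | first portion at the start, last at 1.0 h | 80 min |
| alpha | 0.25 M | 0.500 M | everything together at the start | 80 min |
| beta | 0.25 M | 0.500 M (fed, over 1.0 h) | all else is in the flask from the start; the feed brings no volume worth counting | 80 min |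
| theta | 0.25 M (fed, over 1.0 h) | 0.500 M | all else is in the flask from the start; the feed brings no volume worth counting | 80 min |

- red (time / min: D / %, Z / %): 4.00: 12, 84; 12.0: 36, 67; 20.0: 50, 49; 30.0: 64, 35; 50.0: 81, 21
- blue (time / min: D / %, Z / %): 12.0: 17, 78; 25.0: 35, 64; 40.0: 45, 55; 50.0: 52, 47; 60.0: 57, 43
- teal (time / min: D / %, Z / %): 5.00: 31, 66; 10.0: 52, 47; 20.0: 73, 23; 30.0: 85, 12; 60.0: 103, 3
- ochre (time / min: D / %, Z / %): 6.00: 18, 81; 15.0: 39, 58; 30.0: 56, 43; 50.0: 66, 33; 60.0: 74, 28

(scatter of a reading: 1.5 percentage points)

* the flask that comes out highest in amount of D, in percent of the Z charged, or "all alike" when all lie within 1.5 percentage points (zeta / alpha / beta / theta / all alike)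
* D at the end, in percent of the Z charged, zeta
* D at the end, in percent of the Z charged, alpha
* D at the end, in percent of the Z charged, beta
* D at the end, in percent of the Z charged, theta

- amounts and yields of D count E too
- given per volume of solution although it is solid: E
- on the list of suspects stand: Z + L <-> J; J -> D; L -> G; E <-> D

Per molar of L and per minute, Z is used at a pace read from the red run: at 30.0 min it stands at 35%, and with one L spent per Z the second-order law gives the reading k = 0.0876 /M/min. Hold L at its charge less half the Z charge and the reckoning becomes pseudo-first-order, with τ = 30.5 min, the Z life: Z in contact with L for a time a survives as exp(−a/τ).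

In alpha, a equals 80 min, so the reckoning puts D at 92.8%. In zeta, portions arrive 15.0 min apart, and averaging their survivals leaves 24.4% of Z in the reckoning, which puts D at 75.6%. Averaging over the feed gives theta 77.4%. Beta, with L fed, has a mean contact of 50.0 min and gives 80.6%. Alpha leads this reckoning because its contact of 80 min is longer than the mean contact of 50.0 min in the flasks that receive a charge over time.

The forecast says alpha: alpha 90%, beta 78%, theta 76%, zeta 74.6%, each below this reckoning. Its ground: “Having everything present from the start wins.”

The flasks give alpha 89.5%, beta 77.1%, theta 75.1%, zeta 73.5%, so alpha stands highest, as forecast. Alpha's D moves by 5 points with L charged at 0.428 M or 0.614 M, so a run showing alpha's D that far from its present value is what it would take to put the forecast's 90% out. In zeta, τ reckons the last portion to hold 10.4% of the Z charged at the end, when the flask holds 26.2% of Z.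

    Z + L ⇌ J (K = 0.0670 /M, k = 0.00370 /M/s)
    J → D (k = 0.0340 /s)
    L → G (k = 2.00 × 10⁻⁶ /s)
    E ⇌ D, rate k4*(cs4 - [D]) while solid is left; crystals form when [D] > cs4 (solubility = 7.30 mM, k = 0.140 /s)

For the neighbour of zeta with 0.30 M of L, the reckoned life lengthens to 65.3 min, and the reckoned portions give D of 51.0%. That flask gives 55.2%, with Z at 44.5%.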